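What could not change was each hand's substrate plus its product, which stayed equal to that hand's charge, and precatalyst plus catalyst plus idle complex, which stayed equal to the catalyst charged.

- south-east: left-handed substrate 0.50 M; coupling partner 0.600 M; precatalyst 100 mM; added ligand 570 mM; right-handed substrate 0.50 M; time 25 min
- south-west: left-handed substrate 0.50 M; coupling partner 1.80 M; precatalyst 100 mM; added ligand 570 mM; right-handed substrate 0.50 M; time 25 min

    coupling partner + catalyst + left-handed substrate → catalyst + left-handed product (k1 = 1.0 M⁻² min⁻¹)
    coupling partner + catalyst + right-handed substrate → catalyst + right-handed product (k2 = 0.041 M⁻² min⁻¹)
    catalyst + added ligand ⇌ idle complex (K3 = 2.4 M⁻¹, k3 = 3.3 M⁻¹ min⁻¹)
    precatalyst → catalyst (k4 = 0.074 min⁻¹)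

- catalyst is single-handed; left-handed substrate and right-handed substrate are mirror images of each other, charged as a racemate, each of them at the stated concentration
- run time (south-east): 25 min

* which of these there is most of at the end, counted by the substrate in it, south-east (right-handed product / left-handed substrate / left-handed product / right-handed substrate)
* which of these there is most of at the end, counted by the substrate in it, south-west (right-handed product / left-handed substrate / left-handed product / right-handed substrate)
* how much there is at the end of the one of these that leads, in percent of the left-handed substrate and right-handed substrate together charged: south-east
* how much there is at the end of the one of these that leads, in percent of the left-handed substrate and right-handed substrate together charged: south-west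

I kept the books in fractions of the substrate charge, both hands together.

1. In south-east the coupling partner was, by its charge, the limiting reagent against both hands together, at 60.0% of the substrate charge. In south-west the substrates were limiting.

2. The forward binding of added ligand alone, at the ligand's charge, had a half-life of 0.368 min, far shorter than the 9.4 min of activation. So I let activated catalyst split at once, with a free share of 42.2%.

3. I replaced the curves by their means. Over the run, the mean activated fraction was 54.4%. The exposure therefore came to 0.575 M·min: the time integral of free catalyst. The coupling partner does not enter it, so I used it for both flasks.

4. Each hand decays in a pseudo-first-order way, so the fraction left is the exponential of minus rate constant times mean partner times exposure. The selectivity factor is 24.4.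

5. With the partner held at its charge, I reckoned that south-east used 15.3% of the substrate charge. Half of that consumption lowered the mean partner to 87.3% of its charge. This correction moved left-handed substrate by 1.6 percentage points.

6. My south-east books closed at left-handed substrate 37.0%, right-handed substrate 49.4%, left-handed product 13.0% and right-handed product 0.613%. Right-handed substrate led in these books.

7. In south-west, first-pass use of 34.3% gave a mean partner of 90.5%. My south-west books closed at left-handed substrate 19.6%, right-handed substrate 48.1% and left-handed product 30.4%. Right-handed substrate led in these books too.

The forecast named right-handed substrate at 49.4% for south-east and right-handed substrate at 48% for south-west, holding that “the roughly 24-fold slower right-handed substrate barely moves”.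

The simulation gave right-handed substrate at 49.4% in south-east and right-handed substrate at 48.0% in south-west, with left-handed substrate at 36.3% and 18.8%.

South-east kept 73% of its left-handed charge, which reads back through my mean partner as an exposure of 0.609 M·min, beside my 0.575 M·min. The neighbouring flask, south-east with 0.97 M of added ligand, took the same reckoning. I reckoned its free share at 30.0% and its exposure at 0.409 M·min, with a mean partner of 90.5%. That gave left-handed substrate 40.0% and right-handed substrate 49.5%. The neighbouring flask held left-handed substrate at 39.5%, left-handed product at 10.5% and right-handed substrate at 49.5%.

The rate constants come from no measurement; what happens was integrated by code.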